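If we run these flasks again, the thing to watch is how the substrate divides between its two exits.

all flasks: substrate 5.0 mM; catalyst 19 µM; time 15 s

| run | remark | temperature |
|---|---|---|
| west | at 90 °C until 8.0 s, from then on at 30 °C |  |
| east |  | 60 °C |
| north-west |  | 90 °C |
| south-east |  | 30 °C |

    substrate + catalyst → catalyst + target (k1 = 2800 /M/s, Ea1 = 39.0 kJ/mol)
    substrate → side product (k2 = 0.024 /s, Ea2 = 92.0 kJ/mol)
    crystals ⇌ target, rate k3*(cs3 - [target]) while solid is left; crystals form when [target] > cs3 (cs3 = 0.13 mM, k3 = 1.1 /s)
    (constants at 60 °C)

- amounts and yields of target count crystals too
- given per volume of solution although it is solid: crystals
- at 60 °C the constants are as listed, elsewhere as the activation energies make them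

* the best flask by amount of target, in percent of the substrate charged; "all alike" if 1.5 percentage points covers them all (west / east / north-west / south-east / all alike)
* amount of target at the end, in percent of the substrate charged, west
* amount of target at the end, in percent of the substrate charged, east
* amount of target at the end, in percent of the substrate charged, north-west
* amount of target at the end, in percent of the substrate charged, south-east

Here is the note for the bench. Each flask holds substrate and a small charge of catalyst, which the catalysed step gives back, so c(catalyst) stays at its charge and both losses of substrate are pseudo-first-order. Crystals are target in another form and are counted, so we leave them alone.

We carry one quantity, the balance catalyst at 90 °C: the constant of the side step over that of the catalysed step, which is the amount of catalyst at which the two steps use substrate equally fast, 41.6 µM. The side step has the higher activation energy, so this ratio rises with temperature: it is 8.57 µM at 60 °C and 1.29 µM at 30 °C. Our charge of 19 µM lies above the value at 60 °C and below the one at 90 °C, so control passes to the side step between these temperatures. The selectivity is c(catalyst) over c(catalyst) plus the balance value.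

At 90 °C the substrate lifetime is 1.84 s, shorter than the 8.0 s before west is cooled. We therefore expect 31.3% in north-west and 31.3% in west. At 60 °C the lifetime is 13.0 s, which gives 47.3% in east. At 30 °C it is 70.9 s, longer than the run, which gives 17.9% in south-east. Our pick is east.

The forecast names east, with 31% for west, 47.3% for east, 31.3% for north-west and 17.9% for south-east, reckoning from “the catalytic share of the rate times the conversion reached”.

The simulation gives east as best, with 31.0% for west, 47.3% for east, 31.3% for north-west and 17.9% for south-east.

The forecast held. In north-west, taking the side step away lifts target from 31.3% to 92.2%, so that step is the main reason for the low yield there, while the low solubility of target makes no difference. West reached its cooling at 8.00 s with 1.30% substrate left, so the cold stage had little to divide. In the neighbour flask, which is west with 0.076 mM catalyst, the charge stands above the balance catalyst, and the selectivity at 90 °C comes to 64.6%. The run gives 64.6%.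

All constants are those of an exercise; the rest is arithmetic.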